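In ring A the carboxyl carbon C1 sits between two oxygenated carbons (C2, C6), C3 carries the chiral side chain and C4 and C5 bear only hydrogen: the enol pattern of an open-chain 2-acyl-3-oxo ester. Ring A is therefore made from a chain. Ring-closing metathesis joins the allyl ketone carbon C4 to the 1,1-disubstituted enone carbon C3, expels ethylene and, after spontaneous enolisation, delivers the 2,6-dihydroxybenzoate with the stereocentre already in place. The precursor is the 2-(trimethylsilyl)ethyl ester of a tricarbonyl, made by C-acylation of an allyl β-keto ester with a Morita–Baylis–Hillman-derived acid chloride; ring B is attached afterwards by SNAr.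

Key step: step 6

Remark: ring A is numbered as in the target (C1 carboxyl, C2 methoxy, C3 side chain, C6 aryloxy); the priorities at the stereocentre (O > sp2 carbon > CH2 > H) are the same from the Morita–Baylis–Hillman adduct to the target, so the (R) adduct is the one required and the descriptor stays R throughout.

Step 1
Reactants: 1 3-methylbutanal; 2 1,1,1,3,3,3-hexafluoropropan-2-yl prop-2-enoate
Product: 3 1,1,1,3,3,3-hexafluoropropan-2-yl (3R)-3-hydroxy-5-methyl-2-methylidenehexanoate
Conditions: β-isocupreidine (10 mol%), DMF, −55 °C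
Reagents that add atoms: none
Why: Morita–Baylis–Hillman reaction under bifunctional amine catalysis, in which the quinidine-derived amine adds to the activated acrylate and its phenolic OH organises the aldol step on one aldehyde face, so that the (R) carbinol should form with high enantiomeric purity, a level that plain methyl acrylate is not expected to reach.

Step 2
Reactants: 3 1,1,1,3,3,3-hexafluoropropan-2-yl (3R)-3-hydroxy-5-methyl-2-methylidenehexanoate
Product: 4 1,1,1,3,3,3-hexafluoropropan-2-yl (3R)-3-methoxy-5-methyl-2-methylidenehexanoate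
Conditions: Me3OBF4, 1,8-bis(dimethylamino)naphthalene, CH2Cl2, 0 °C to rt
Reagents that add atoms: trimethyloxonium tetrafluoroborate, C[O+](C)C.F[B-](F)(F)F
Why: O-alkylation with Meerwein's salt, buffered by a non-nucleophilic base, methylates the hindered allylic alcohol without attacking the activated ester and without the alkoxide that would invite retro-aldol or allylic (SN2') displacement, so the stereocentre is untouched.

Step 3
Reactants: 4 1,1,1,3,3,3-hexafluoropropan-2-yl (3R)-3-methoxy-5-methyl-2-methylidenehexanoate
Product: 5 (3R)-3-methoxy-5-methyl-2-methylidenehexanoic acid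
Conditions: LiOH, THF/H2O, 0 °C; then cold 1 M HCl
Reagents that add atoms: lithium hydroxide, [Li+].[OH-]
Why: Saponification of an activated ester: hydroxide cleaves the hexafluoroisopropyl ester at 0 °C well before it could add to the acrylate, and the stereocentre carries no acidic hydrogen, so it cannot epimerise.

Step 4
Reactants: 6 but-3-enoic acid; 7 2,2-dimethyl-1,3-dioxane-4,6-dione (Meldrum's acid)
Product: 9 2-(trimethylsilyl)ethyl 3-oxohex-5-enoate, via acyl Meldrum's acid 8 (not isolated)
Conditions: DCC, DMAP, CH2Cl2, 0 °C; then Me3SiCH2CH2OH, toluene, 80 °C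
Reagents that add atoms: 2-(trimethylsilyl)ethanol, C[Si](C)(C)CCO
Why: C-acylation of Meldrum's acid under carbodiimide/DMAP activation, then thermal loss of acetone and CO2 to an acyl ketene that the alcohol traps, is a standard β-keto ester synthesis, and it installs the fluoride-cleavable ester that later frees the doubly ortho-substituted acid without hydroxide.

Step 5
Reactants: 5 (3R)-3-methoxy-5-methyl-2-methylidenehexanoic acid; 9 2-(trimethylsilyl)ethyl 3-oxohex-5-enoate
Product: 11 2-(trimethylsilyl)ethyl (5R)-2-(but-3-enoyl)-5-methoxy-7-methyl-4-methylidene-3-oxooctanoate, via acid chloride 10 (not isolated)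
Conditions: Me2C=C(Cl)NMe2, CH2Cl2, 0 °C to rt (on 5); then 9, MgCl2, pyridine, CH2Cl2, 0 °C; cold 1 M HCl
Reagents that add atoms: none
Why: Soft-enolisation C-acylation (Rathke MgCl2/amine conditions): the magnesium chelate of the β-keto ester reacts at carbon with the acid chloride, which Ghosez's chloroenamine makes without free HCl, and the product stays masked as its magnesium chelate until the cold acidic quench, which limits O-acylation, conjugate addition to the enone and migration of the allyl double bond.

Step 6
Reactants: 11 2-(trimethylsilyl)ethyl (5R)-2-(but-3-enoyl)-5-methoxy-7-methyl-4-methylidene-3-oxooctanoate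
Product: 13 2-(trimethylsilyl)ethyl 2,6-dihydroxy-3-[(1R)-1-methoxy-3-methylbutyl]benzoate, via cyclohexenedione carboxylate 12 (not isolated)
Conditions: second-generation Grubbs catalyst (H2IMes)(PCy3)Cl2Ru=CHPh (5 mol%), 1,4-benzoquinone (10 mol%), CH2Cl2 (0.005 M), 40 °C
Reagents that add atoms: none
Why: Ring-closing olefin metathesis followed by tautomerisation to the arene, a known metathesis benzannulation: the ruthenium benzylidene exchanges onto the monosubstituted allyl alkene, the new alkylidene adds in a [2+2] sense to the 1,1-disubstituted enone alkene, and cycloreversion of the ruthenacyclobutane creates the C3=C4 bond while the two methylidene carbons leave as ethylene. Ring A is closed as a six-membered carbocycle by intramolecular alkene–alkene exchange (diene RCM giving an endocyclic trisubstituted alkene), and the cyclohexenedione 12 is a keto tautomer of a resorcinol that enolises at once, so the closure cannot revert. No stereocentre is created; the existing one stays allylic, has no acidic hydrogen and has no hydrogen on the neighbouring alkene carbon, so neither epimerisation nor loss of methanol is open to it. Regiochemistry is fixed by connectivity, because the carbon that bears the side chain is the one that becomes C3, between C2–O and C4–H. The selectivity that matters is ring closure over migration of the allyl double bond and over intermolecular metathesis: the hydrogen-bonded enol of the tricarbonyl holds both alkenes on one side of a planar chelate, high dilution disfavours dimers, and benzoquinone intercepts ruthenium hydrides.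

Step 7
Reactants: 14 2-bromo-1-fluoro-4-methylbenzene
Product: 15 3-bromo-2-fluoro-5-methylbenzaldehyde
Conditions: LiN(iPr)2, THF, −78 °C; then DMF, −78 °C; aq. HCl
Reagents that add atoms: N,N-dimethylformamide, CN(C)C=O
Why: Directed ortho-lithiation and formylation: the amide base removes the ring hydrogen next to fluorine (the most acidic one, whereas the position between bromine and methyl is hindered), and the aryllithium, kept at −78 °C to avoid benzyne formation, is trapped by DMF.

Step 8
Reactants: 13 2-(trimethylsilyl)ethyl 2,6-dihydroxy-3-[(1R)-1-methoxy-3-methylbutyl]benzoate; 15 3-bromo-2-fluoro-5-methylbenzaldehyde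
Product: 16 2-(trimethylsilyl)ethyl 6-(2-bromo-6-formyl-4-methylphenoxy)-2-hydroxy-3-[(1R)-1-methoxy-3-methylbutyl]benzoate
Conditions: K2CO3, DMF, 60 °C
Reagents that add atoms: none
Why: Nucleophilic aromatic substitution (SNAr) through a Meisenheimer adduct: the fluoride ortho to the formyl group and next to the inductively withdrawing bromine is displaced by the C6 phenoxide, the less hindered of the two ring A oxygens because C2–O is buttressed by the branched C3 side chain, and the doubly ortho-substituted electrophile sharpens that steric bias.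

Step 9
Reactants: 16 2-(trimethylsilyl)ethyl 6-(2-bromo-6-formyl-4-methylphenoxy)-2-hydroxy-3-[(1R)-1-methoxy-3-methylbutyl]benzoate
Product: 17 2-(trimethylsilyl)ethyl 6-(2-bromo-6-formyl-4-methylphenoxy)-2-methoxy-3-[(1R)-1-methoxy-3-methylbutyl]benzoate
Conditions: MeI, K2CO3, DMF, rt
Reagents that add atoms: iodomethane, CI
Why: Williamson ether synthesis on the one phenol left (C2–OH), which is hindered and hydrogen-bonded to the ester but is the only acidic site, while the aldehyde has no α-hydrogen and the aryl bromide is inert.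

Step 10
Reactants: 17 2-(trimethylsilyl)ethyl 6-(2-bromo-6-formyl-4-methylphenoxy)-2-methoxy-3-[(1R)-1-methoxy-3-methylbutyl]benzoate
Product: 19 2-(trimethylsilyl)ethyl 6-(2-formyl-6-hydroxy-4-methylphenoxy)-2-methoxy-3-[(1R)-1-methoxy-3-methylbutyl]benzoate, via pinacol boronate 18 (not isolated)
Conditions: B2pin2, Pd(dppf)Cl2 (5 mol%), KOAc, 1,4-dioxane, 90 °C; then NaBO3·4H2O, THF/H2O, rt
Reagents that add atoms: sodium perborate tetrahydrate (NaBO3·4H2O), [Na+].[Na+].O[B-]1(O)OO[B-](O)(O)OO1
Why: Miyaura borylation (oxidative addition of the aryl bromide to zerovalent palladium formed from Pd(dppf)Cl2, acetate-assisted transmetalation with B2pin2) followed by oxidative boron-to-oxygen aryl migration with perborate, two reactions that tolerate aryl aldehydes, esters and ethers and that place the ring B oxygen without a protecting group ever being carried on that ring.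

Step 11
Reactants: 19 2-(trimethylsilyl)ethyl 6-(2-formyl-6-hydroxy-4-methylphenoxy)-2-methoxy-3-[(1R)-1-methoxy-3-methylbutyl]benzoate
Product: 20 6-(2-formyl-6-hydroxy-4-methylphenoxy)-2-methoxy-3-[(1R)-1-methoxy-3-methylbutyl]benzoic acid (the target)
Conditions: Bu4NF, THF, 0 °C to rt; then cold dilute HCl
Reagents that add atoms: none
Why: Fluoride-triggered fragmentation of a 2-(trimethylsilyl)ethyl ester (attack at silicon, loss of ethylene and Me3SiF) frees the acid without a nucleophile having to reach the doubly ortho-substituted carbonyl, so the aldehyde, both methyl ethers and the stereocentre are left alone.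

Compound list
1 | 3-methylbutanal | CC(C)CC=O | starting material
2 | 1,1,1,3,3,3-hexafluoropropan-2-yl prop-2-enoate | C=CC(=O)OC(C(F)(F)F)C(F)(F)F | starting material
3 | 1,1,1,3,3,3-hexafluoropropan-2-yl (3R)-3-hydroxy-5-methyl-2-methylidenehexanoate | C=C(C(=O)OC(C(F)(F)F)C(F)(F)F)[C@@H](CC(C)C)O | intermediate
4 | 1,1,1,3,3,3-hexafluoropropan-2-yl (3R)-3-methoxy-5-methyl-2-methylidenehexanoate | C=C(C(=O)OC(C(F)(F)F)C(F)(F)F)[C@@H](CC(C)C)OC | intermediate
5 | (3R)-3-methoxy-5-methyl-2-methylidenehexanoic acid | C=C(C(=O)O)[C@@H](CC(C)C)OC | intermediate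
6 | but-3-enoic acid | C=CCC(=O)O | starting material
7 | 2,2-dimethyl-1,3-dioxane-4,6-dione (Meldrum's acid) | CC1(C)OC(=O)CC(=O)O1 | starting material
8 | 5-(1-hydroxybut-3-en-1-ylidene)-2,2-dimethyl-1,3-dioxane-4,6-dione | C=CCC(O)=C1C(=O)OC(C)(C)OC1=O | intermediate (not isolated)
9 | 2-(trimethylsilyl)ethyl 3-oxohex-5-enoate | C=CCC(=O)CC(=O)OCC[Si](C)(C)C | intermediate
10 | (3R)-3-methoxy-5-methyl-2-methylidenehexanoyl chloride | C=C(C(=O)Cl)[C@@H](CC(C)C)OC | intermediate (not isolated)
11 | 2-(trimethylsilyl)ethyl (5R)-2-(but-3-enoyl)-5-methoxy-7-methyl-4-methylidene-3-oxooctanoate | C=CCC(=O)C(C(=O)OCC[Si](C)(C)C)C(=O)C(=C)[C@@H](CC(C)C)OC | intermediate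
12 | 2-(trimethylsilyl)ethyl 3-[(1R)-1-methoxy-3-methylbutyl]-2,6-dioxocyclohex-3-ene-1-carboxylate | O=C1CC=C([C@@H](CC(C)C)OC)C(=O)C1C(=O)OCC[Si](C)(C)C | intermediate (not isolated)
13 | 2-(trimethylsilyl)ethyl 2,6-dihydroxy-3-[(1R)-1-methoxy-3-methylbutyl]benzoate | C[Si](C)(C)CCOC(=O)c1c(O)c([C@@H](CC(C)C)OC)ccc1O | intermediate
14 | 2-bromo-1-fluoro-4-methylbenzene | Cc1ccc(F)c(Br)c1 | starting material
15 | 3-bromo-2-fluoro-5-methylbenzaldehyde | Cc1cc(Br)c(F)c(C=O)c1 | intermediate
16 | 2-(trimethylsilyl)ethyl 6-(2-bromo-6-formyl-4-methylphenoxy)-2-hydroxy-3-[(1R)-1-methoxy-3-methylbutyl]benzoate | C[Si](C)(C)CCOC(=O)c1c(O)c([C@@H](CC(C)C)OC)ccc1Oc1c(Br)cc(C)cc1C=O | intermediate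
17 | 2-(trimethylsilyl)ethyl 6-(2-bromo-6-formyl-4-methylphenoxy)-2-methoxy-3-[(1R)-1-methoxy-3-methylbutyl]benzoate | C[Si](C)(C)CCOC(=O)c1c(OC)c([C@@H](CC(C)C)OC)ccc1Oc1c(Br)cc(C)cc1C=O | intermediate
18 | 2-(trimethylsilyl)ethyl 6-[2-formyl-4-methyl-6-(4,4,5,5-tetramethyl-1,3,2-dioxaborolan-2-yl)phenoxy]-2-methoxy-3-[(1R)-1-methoxy-3-methylbutyl]benzoate | C[Si](C)(C)CCOC(=O)c1c(OC)c([C@@H](CC(C)C)OC)ccc1Oc1c(B2OC(C)(C)C(C)(C)O2)cc(C)cc1C=O | intermediate (not isolated)
19 | 2-(trimethylsilyl)ethyl 6-(2-formyl-6-hydroxy-4-methylphenoxy)-2-methoxy-3-[(1R)-1-methoxy-3-methylbutyl]benzoate | C[Si](C)(C)CCOC(=O)c1c(OC)c([C@@H](CC(C)C)OC)ccc1Oc1c(O)cc(C)cc1C=O | intermediate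
20 | 6-(2-formyl-6-hydroxy-4-methylphenoxy)-2-methoxy-3-[(1R)-1-methoxy-3-methylbutyl]benzoic acid | COc1c([C@@H](CC(C)C)OC)ccc(Oc2c(O)cc(C)cc2C=O)c1C(=O)O | target

Total step count: 11. Longest linear sequence: 9 steps (steps 1, 2, 3, 5, 6, 8, 9, 10, 11, from 3-methylbutanal).

Steps most likely to fail

Step 6 (ring-closing metathesis). Ruthenium hydrides may shift the allyl double bond into conjugation before the ring closes, the acidic chelating enol may tie up the catalyst, or chains may couple with each other instead of cyclising. The fallback sets out from 11 and closes the ring on a different substrate class, a neutral silyl enol ether with no free enol. Treatment of 11 with t-BuMe2SiOTf and Et3N in CH2Cl2 at −78 °C would give 2-(trimethylsilyl)ethyl (5R)-2-{1-[(tert-butyldimethylsilyl)oxy]but-3-en-1-ylidene}-5-methoxy-7-methyl-4-methylidene-3-oxooctanoate F1. Silicon is expected on the less hindered allyl-ketone oxygen, and the isomer silylated on the other ketone oxygen would converge. Ring-closing metathesis of this triene with the same ruthenium catalyst, followed by tautomerisation of the dienone, would give 2-(trimethylsilyl)ethyl 6-[(tert-butyldimethylsilyl)oxy]-2-hydroxy-3-[(1R)-1-methoxy-3-methylbutyl]benzoate F2. Et3N·3HF in THF would then remove the aryl silyl group without touching the silylethyl ester, and the route is rejoined at 13.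

Step 5 (C-acylation). Conjugate addition of the magnesium enolate to the α-substituted acryloyl unit, or later of the enol oxygen to the enone with closure of a dihydropyranone, may compete with C-acylation, and the allyl ketone may drift into conjugation on long contact with base. The fallback sets out from 5 and exchanges the roles of the two fragments. Coupling of 5 with Meldrum's acid 7 (DCC, DMAP, CH2Cl2, 0 °C) would give 5-[(3R)-1-hydroxy-3-methoxy-5-methyl-2-methylidenehexylidene]-2,2-dimethyl-1,3-dioxane-4,6-dione F3. Heating with 2-(trimethylsilyl)ethanol in toluene would give 2-(trimethylsilyl)ethyl (5R)-5-methoxy-7-methyl-4-methylidene-3-oxooctanoate F4. In the magnesium chelate of this β-keto ester the enone carbonyl is part of the enolate and no longer an acceptor. C-acylation of the chelate (MgCl2, pyridine, CH2Cl2, 0 °C) with but-3-enoyl chloride F5, made from 6 with oxalyl chloride, would give 11, where the route is rejoined.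

Step 8 (SNAr). Arylation may occur at the more hindered C2 oxygen or at both oxygens. At the temperature needed, the ortho/para-hydroxybenzyl ether may lose methanol through a quinone methide, which would erode the stereocentre, and the fluoride released may cleave the silylethyl ester. The fallback sets out from 13 and differentiates the two phenols by protection before the ether is formed. iPr3SiOTf and 2,6-lutidine in CH2Cl2 at −78 °C would silylate the less hindered C6 oxygen to give 2-(trimethylsilyl)ethyl 2-hydroxy-3-[(1R)-1-methoxy-3-methylbutyl]-6-{[tri(propan-2-yl)silyl]oxy}benzoate F6. MeI and K2CO3 in acetone would methylate C2–OH to give 2-(trimethylsilyl)ethyl 2-methoxy-3-[(1R)-1-methoxy-3-methylbutyl]-6-{[tri(propan-2-yl)silyl]oxy}benzoate F7. Et3N·3HF in THF would free 2-(trimethylsilyl)ethyl 6-hydroxy-2-methoxy-3-[(1R)-1-methoxy-3-methylbutyl]benzoate F8, which has a single phenol and no ortho-hydroxybenzyl ether. Its SNAr with 15 (K2CO3, DMF) would give 17 directly, so the route is rejoined after step 9.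

Further compounds
F1 | step 6 | 2-(trimethylsilyl)ethyl (5R)-2-{1-[(tert-butyldimethylsilyl)oxy]but-3-en-1-ylidene}-5-methoxy-7-methyl-4-methylidene-3-oxooctanoate | C=CCC(O[Si](C)(C)C(C)(C)C)=C(C(=O)OCC[Si](C)(C)C)C(=O)C(=C)[C@@H](CC(C)C)OC
F2 | step 6 | 2-(trimethylsilyl)ethyl 6-[(tert-butyldimethylsilyl)oxy]-2-hydroxy-3-[(1R)-1-methoxy-3-methylbutyl]benzoate | C[Si](C)(C)CCOC(=O)c1c(O)c([C@@H](CC(C)C)OC)ccc1O[Si](C)(C)C(C)(C)C
F3 | step 5 | 5-[(3R)-1-hydroxy-3-methoxy-5-methyl-2-methylidenehexylidene]-2,2-dimethyl-1,3-dioxane-4,6-dione | C=C(C(O)=C1C(=O)OC(C)(C)OC1=O)[C@@H](CC(C)C)OC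
F4 | step 5 | 2-(trimethylsilyl)ethyl (5R)-5-methoxy-7-methyl-4-methylidene-3-oxooctanoate | C=C(C(=O)CC(=O)OCC[Si](C)(C)C)[C@@H](CC(C)C)OC
F5 | step 5 | but-3-enoyl chloride | C=CCC(=O)Cl
F6 | step 8 | 2-(trimethylsilyl)ethyl 2-hydroxy-3-[(1R)-1-methoxy-3-methylbutyl]-6-{[tri(propan-2-yl)silyl]oxy}benzoate | C[Si](C)(C)CCOC(=O)c1c(O)c([C@@H](CC(C)C)OC)ccc1O[Si](C(C)C)(C(C)C)C(C)C
F7 | step 8 | 2-(trimethylsilyl)ethyl 2-methoxy-3-[(1R)-1-methoxy-3-methylbutyl]-6-{[tri(propan-2-yl)silyl]oxy}benzoate | C[Si](C)(C)CCOC(=O)c1c(OC)c([C@@H](CC(C)C)OC)ccc1O[Si](C(C)C)(C(C)C)C(C)C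
F8 | step 8 | 2-(trimethylsilyl)ethyl 6-hydroxy-2-methoxy-3-[(1R)-1-methoxy-3-methylbutyl]benzoate | C[Si](C)(C)CCOC(=O)c1c(OC)c([C@@H](CC(C)C)OC)ccc1O
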